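The data are simulated from invented constants; the scatter is artificial.

Your vessel, the birch run, held 0.200 M of starting material, the limiting reagent by charge, with 0.400 M of coupling partner. Your hunch was that it stalls because the main step uses up the partner. I checked that against the readings.

| flask | starting material | coupling partner | time |
|---|---|---|---|
| birch | 0.200 M | 0.400 M |  |
| oak | 0.0800 M | 0.280 M |  |
| larch | 0.300 M | 0.400 M |  |
| alder | 0.200 M | 0.400 M | 64 min |

| run | time / min | [starting material] / M |
|---|---|---|
| birch run | 0.64 | 0.194 |
| birch run | 1.2 | 0.184 |
| birch run | 2.3 | 0.173 |
| birch run | 4.4 | 0.163 |
| birch run | 8.4 | 0.142 |
| birch run | 16 | 0.130 |
| oak run | 0.64 | 0.077 |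
| oak run | 1.2 | 0.078 |
| oak run | 2.3 | 0.070 |
| oak run | 4.4 | 0.068 |
| oak run | 8.4 | 0.055 |
| oak run | 16 | 0.056 |
| larch run | 0.64 | 0.283 |
| larch run | 1.2 | 0.274 |
| larch run | 2.3 | 0.261 |
| larch run | 4.4 | 0.236 |
| larch run | 8.4 | 0.219 |
| larch run | 16 | 0.197 |

(standard deviation of a reading: 0.003 M)

1. reaction order in [coupling partner] at the outset, round the charge of the birch run, defined at two percent of the starting material turned into target
2. reaction order in [starting material] at the outset, round the charge of the birch run, defined at two percent of the starting material turned into target (one fixed amount of target, the same in the runs compared)
3. starting material in the alder run at 64 min, as a share of the starting material charged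
4. which of these the readings show (the product binds the second partner / the substrate pairs with itself / the second partner is lost in pairs / the two partners rest in a complex / the product speeds the reaction / nothing beyond the main steps)

- Overall: starting material + coupling partner -> target.
- Constant volume, constant temperature.
- "The second partner" is coupling partner.
- An order is taken over about fifteen percent of the charge, up and down.

1. In the birch run, [starting material] fell by 0.0700 M by 16 min, so the main step left 0.330 M of partner. That is a drop by a factor of 1.21. Yet the fall of ln[starting material] per minute went from 0.0695 /min over the first 1.2 min to 0.0116 /min between 8.4 min and 16 min, a factor of 5.99. So the partner must be going some other way.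

2. The larch run lost more starting material, 0.103 M by 16 min, yet ln([starting material] at the start/[starting material]) there reached 0.421 against 0.431 in the birch run. The gap of 0.0102 between these two readings is smaller than its scatter of about 0.0276, so they neither show an effect of target nor exclude one. I put the order in starting material near 1, and the order in partner near 1 only as an assumption, since these two runs share 0.400 M of partner and do not show that order.

3. I took the partner to be lost in pairs, and solved the two ends. Early on, ln[starting material] falls at 0.0695 /min. Late, the partner falls as one over time, so ln[starting material] falls by a fixed amount for each unit of ln(time). I call this amount the late gain 0.175, read in the birch run from 4.4 min to 16 min. With pair loss it holds no charge of partner. The two ends join at 2.52 min.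

4. The alder run has the birch charge, and 16 min lies past that join. Carrying the late gain to 64 min gave me 51.0% of the charge.

The forecast gave 51% (45% to 57%), orders 1.01 and 1.13, and "the second partner is lost in pairs", on the ground that “something else is removing the coupling partner”.

The alder run gave 55.3%, with orders 1.0 in partner and 1.1 in starting material; the readings show that the second partner is lost in pairs. The fit with the true steps gave 52.2%.

    starting material + coupling partner → target (0.2106 /M/min)
    target + coupling partner → side product (0.5712 /M/min)
    2 coupling partner → lost reagent (0.3162 /M/min)

From the 16 min birch reading to this result, the late gain came to 0.116, against my 0.175. Carried on the oak run from 4.4 min to 16 min, my 0.175 gives 0.0542 M, and the reading there is 0.056 M.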